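**Retrosynthetic overview**
- The diene is made last: Negishi C11–C12 coupling of an (E)-vinyl iodide (from benzyl bromide and propynyl Grignard) with the alkenylalane obtained by carboalumination of a terminal alkyne on the finished peroxylactone.
- The C6 quaternary centre comes from C-methylation of a bicyclic peroxyketal through its peroxycarbenium ion (the new step).
- The 1,2-dioxane comes from cobalt-catalysed aerobic ring expansion of a lactone-fused cyclobutanol, with O2 inserted into the C3–C6 bond (the key step).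
- The cyclobutanol comes from Grignard addition of a chiral-pool C7–C11 bromide to a bicyclic cyclobutanone, itself made by an auxiliary-controlled keteniminium [2+2] on α-angelica lactone.
- Ring order: γ-lactone (bought in α-angelica lactone), then cyclobutane, then 1,2-dioxane.

Locants C1–C14 follow the target: lactone C1(=O), C2, C3 (CH–OO), C4 (C–CH3, lactone O), C5, C6 (C–CH3, OO), side chain C7–C14 (C8 stereocentre, C10=C11, C12=C13, phenyl on C14). The target is (3R,4R,6R,8S,10E,12E).

The enantiomer of auxiliary 2 is chosen to give the (1R,5R)-cyclobutanone 7 in step 2.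

Step 1
Reactants: 1 acetyl chloride; 2 trans-2,5-dimethylpyrrolidine (the enantiomer that delivers 7 in step 2)
Product: 3 1-(trans-2,5-dimethylpyrrolidin-1-yl)ethan-1-one
Conditions: Et3N, CH2Cl2, 0 °C → rt
Reagents that add atoms: none
Why: N-acylation of the secondary amine by the acid chloride gives the tertiary acetamide needed for keteniminium generation; no stereocentre is formed or touched.

Step 2
Reactants: 3 1-(trans-2,5-dimethylpyrrolidin-1-yl)ethan-1-one; 4 α-angelica lactone (5-methylfuran-2(3H)-one)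
Product: 7 (1R,5R)-1-methyl-2-oxabicyclo[3.2.0]heptane-3,6-dione, via keteniminium triflate 5 (not isolated), via cyclobutaniminium triflate 6 (not isolated)
Conditions: Tf2O, 2,4,6-collidine, ClCH2CH2Cl, −20 °C → rt; 4, reflux; then H2O, NaHCO3, rt
Reagents that add atoms: water, O
Why: Ghosez keteniminium–alkene [2+2] cycloaddition, in which the electrophilic central carbon of 5 bonds to the nucleophilic C3 of the enol lactone and its CH2 closes onto the oxygen-stabilised C4 cation, so the cis-fused ring forms with the C2-symmetric pyrrolidine shielding one alkene face (this sets C4 and, provisionally, C3), and hydrolysis of 6 releases the cyclobutanone.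

Step 3
Reactants: 8 (S)-3-bromo-2-methylpropan-1-ol; 9 ethynyltrimethylsilane
Product: 12 (S)-(5-bromo-4-methylpent-1-yn-1-yl)trimethylsilane, via primary triflate 10 (not isolated), via lithium trimethylsilylacetylide 11 (not isolated)
Conditions: 9, n-BuLi, THF, −78 °C; separately 8, Tf2O, 2,6-lutidine, CH2Cl2, −78 °C; combine, THF/DMPU, −78 → −20 °C
Reagents that add atoms: none
Why: SN2 alkynylation of a primary alkyl triflate by a lithium acetylide at low temperature is far faster than displacement of the primary bromide, and the chiral-pool C8 stereocentre is not involved.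

Step 4
Reactants: 12 (S)-(5-bromo-4-methylpent-1-yn-1-yl)trimethylsilane; 7 (1R,5R)-1-methyl-2-oxabicyclo[3.2.0]heptane-3,6-dione
Product: 15 (1R,5S,6S)-6-hydroxy-1-methyl-6-[(S)-2-methylpent-4-yn-1-yl]-2-oxabicyclo[3.2.0]heptan-3-one, via Grignard reagent 13 (not isolated), via silylated cyclobutanol 14 (not isolated)
Conditions: 12, Mg, THF, rt; LaCl3·2LiCl (30 mol %), 7, THF, −78 °C; NH4Cl aq; crude: AgNO3 (10 mol %), acetone/H2O, rt
Reagents that add atoms: none
Why: Lanthanum-assisted Grignard 1,2-addition to the strained cyclobutanone outruns lactone attack and enolisation and occurs from the convex face (the new C6 carbinol configuration is erased in step 5), and silver-catalysed protodesilylation then frees the terminal alkyne.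

Step 5
Reactants: 15 (1R,5S,6S)-6-hydroxy-1-methyl-6-[(S)-2-methylpent-4-yn-1-yl]-2-oxabicyclo[3.2.0]heptan-3-one
Product: 17 (4aR)-3-hydroxy-4a-methyl-3-[(S)-2-methylpent-4-yn-1-yl]-3,4,4a,7a-tetrahydrofuro[3,2-c][1,2]dioxin-6(7H)-one (C3 epimers in target locants, both C6 anomers), via hydroperoxy ketone 16 (not isolated)
Conditions: Co(acac)2 (20 mol %), O2 (1 atm), ClCH2CH2Cl, 40 °C
Reagents that add atoms: dioxygen, O=O
Why: Cobalt-catalysed aerobic oxidative ring expansion of a tertiary cyclobutanol, in which the alkoxy radical undergoes strain-driven β-scission of the C6–C3 bond (secondary radical, more substituted side), O2 is captured at C3 and the hydroperoxide closes onto the new C6 ketone to give the six-membered peroxyhemiketal; C3 forms without control and is corrected in step 6, while C4 and C8 are untouched.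

Step 6
Reactants: 17 (4aR)-3-hydroxy-4a-methyl-3-[(S)-2-methylpent-4-yn-1-yl]-3,4,4a,7a-tetrahydrofuro[3,2-c][1,2]dioxin-6(7H)-one
Product: 20 (4aR,7aR)-3-methoxy-4a-methyl-3-[(S)-2-methylpent-4-yn-1-yl]-3,4,4a,7a-tetrahydrofuro[3,2-c][1,2]dioxin-6(7H)-one (both C6 anomers), via methyl peroxyketal epimer mixture 18 (not isolated), via butenolide hydroperoxy ketal 19 (not isolated)
Conditions: CSA (10 mol %), MeOH, 0 °C; then Et2NH (0.5 equiv), CF3CH2OH, rt
Reagents that add atoms: methanol, CO
Why: Acid-catalysed exchange of the peroxyhemiketal OH for OMe, then amine-mediated retro-peroxy-Michael/6-exo peroxy-Michael equilibration through butenolide 19, which can only reclose on the face of the lactone carrying the C5 tether and therefore funnels both C3 epimers to the cis-fused lactone (C3 R, H cis to the C4 methyl).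

Step 7
Reactants: 20 (4aR,7aR)-3-methoxy-4a-methyl-3-[(S)-2-methylpent-4-yn-1-yl]-3,4,4a,7a-tetrahydrofuro[3,2-c][1,2]dioxin-6(7H)-one
Product: 22 (3R,4aR,7aR)-3,4a-dimethyl-3-[(S)-2-methylpent-4-yn-1-yl]-3,4,4a,7a-tetrahydrofuro[3,2-c][1,2]dioxin-6(7H)-one, via peroxycarbenium triflate 21 (not isolated)
Conditions: AlMe3 (3 equiv), TMSOTf (1.2 equiv), CH2Cl2, −78 °C
Reagents that add atoms: trimethylaluminium, C[Al](C)C
Why: Proposed new method: TMSOTf ionises the cyclic peroxyketal to peroxycarbenium ion 21 (C6=O+–O) and AlMe3, a non-basic methyl donor, transfers CH3 to C6; in the favoured half-chair the lactone oxygen on C4 is pseudoaxial and the C4 methyl pseudoequatorial, so chair-like axial attack places the new methyl cis to the lactone oxygen (the 6R configuration), whereas the other face would require attack syn to a pseudoaxial C4 methyl; the terminal alkyne should not compete because it would have to form a vinyl cation; the closest known reaction types are Lewis-acid-mediated substitution of cyclic peroxyketals by allylsilanes, silyl enol ethers and Et3SiH through peroxycarbenium ions, and AlMe3 C-methylation of cyclic oxocarbenium ions from ketals and glycosyl-type acetates.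

Step 8
Reactants: 23 benzyl bromide; 24 prop-1-yn-1-ylmagnesium bromide
Product: 25 but-2-yn-1-ylbenzene
Conditions: CuBr·SMe2 (5 mol %), THF, 0 → 50 °C
Reagents that add atoms: none
Why: Copper-catalysed SN2 coupling of an alkynyl Grignard reagent with a benzylic bromide forms the C13–C14 bond.

Step 9
Reactants: 25 but-2-yn-1-ylbenzene
Product: 27 (E)-(3-iodobut-2-en-1-yl)benzene, via alkenylzirconocene chloride 26 (not isolated)
Conditions: Cp2Zr(H)Cl (1.5 equiv), THF, rt → 40 °C; then I2, 0 °C
Reagents that add atoms: iodine, II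
Why: Schwartz hydrozirconation under equilibrating conditions adds H and Zr syn with zirconium on the less hindered methyl-bearing carbon, and iodinolysis with retention gives the (E)-iodide (I trans to CH2Ph), which fixes the C12=C13 geometry.

Step 10
Reactants: 22 (3R,4aR,7aR)-3,4a-dimethyl-3-[(S)-2-methylpent-4-yn-1-yl]-3,4,4a,7a-tetrahydrofuro[3,2-c][1,2]dioxin-6(7H)-one; 27 (E)-(3-iodobut-2-en-1-yl)benzene
Product: 29 (3R,4aR,7aR)-3,4a-dimethyl-3-[(2S,4E,6E)-2,4,6-trimethyl-8-phenylocta-4,6-dien-1-yl]-3,4,4a,7a-tetrahydrofuro[3,2-c][1,2]dioxin-6(7H)-one, via alkenyldimethylalane 28 (not isolated)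
Conditions: AlMe3 (3 equiv), Cp2ZrCl2 (0.3 equiv), H2O (1 equiv), CH2Cl2, −23 °C; then 27, ZnCl2 (1.2 equiv), Pd(PPh3)4 (5 mol %), THF, 0 °C → rt
Reagents that add atoms: trimethylaluminium, C[Al](C)C
Why: Negishi zirconium-catalysed syn-carboalumination of the terminal alkyne gives the (E)-2-methylalkenylalane regioselectively (sets C10=C11), and palladium-catalysed Negishi coupling with 27 after transmetalation to zinc forms the C11–C12 bond with retention of both alkene geometries under conditions in which dialkyl peroxides are expected to survive.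

**Compound list**
1 | acetyl chloride | CC(Cl)=O | starting material
2 | trans-2,5-dimethylpyrrolidine (recoverable auxiliary; one enantiomer, drawn without its configuration here and in 3, 5 and 6) | CC1CCC(C)N1 | starting material
3 | 1-(trans-2,5-dimethylpyrrolidin-1-yl)ethan-1-one | CC(=O)N1C(C)CCC1C | intermediate
4 | α-angelica lactone (5-methylfuran-2(3H)-one) | CC1=CCC(=O)O1 | starting material
5 | trans-1-ethenylidene-2,5-dimethylpyrrolidinium triflate (keteniminium salt) | C=C=[N+]1C(C)CCC1C.[O-]S(=O)(=O)C(F)(F)F | intermediate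
6 | trans-2,5-dimethyl-1-[(1R,5S)-1-methyl-3-oxo-2-oxabicyclo[3.2.0]heptan-6-ylidene]pyrrolidinium triflate | CC1CCC(C)[N+]1=C3C[C@@]2(C)OC(=O)C[C@@H]32.[O-]S(=O)(=O)C(F)(F)F | intermediate
7 | (1R,5R)-1-methyl-2-oxabicyclo[3.2.0]heptane-3,6-dione (cis-fused) | O=C1C[C@@]2(C)OC(=O)C[C@@H]12 | intermediate
8 | (S)-3-bromo-2-methylpropan-1-ol | OC[C@H](C)CBr | starting material
9 | ethynyltrimethylsilane | C#C[Si](C)(C)C | starting material
10 | (S)-3-bromo-2-methylpropyl trifluoromethanesulfonate | FC(F)(F)S(=O)(=O)OC[C@H](C)CBr | intermediate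
11 | lithium (trimethylsilyl)acetylide | [Li]C#C[Si](C)(C)C | intermediate
12 | (S)-(5-bromo-4-methylpent-1-yn-1-yl)trimethylsilane | C[Si](C)(C)C#CC[C@H](C)CBr | intermediate
13 | [(S)-2-methyl-5-(trimethylsilyl)pent-4-yn-1-yl]magnesium bromide | C[Si](C)(C)C#CC[C@H](C)C[Mg]Br | intermediate
14 | (1R,5S,6S)-6-hydroxy-1-methyl-6-[(S)-2-methyl-5-(trimethylsilyl)pent-4-yn-1-yl]-2-oxabicyclo[3.2.0]heptan-3-one | O[C@@]1(C[C@@H](C)CC#C[Si](C)(C)C)C[C@@]2(C)OC(=O)C[C@@H]12 | intermediate
15 | (1R,5S,6S)-6-hydroxy-1-methyl-6-[(S)-2-methylpent-4-yn-1-yl]-2-oxabicyclo[3.2.0]heptan-3-one | O[C@@]1(C[C@@H](C)CC#C)C[C@@]2(C)OC(=O)C[C@@H]12 | intermediate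
16 | (5R)-4-hydroperoxy-5-methyl-5-[(4S)-4-methyl-2-oxohept-6-yn-1-yl]dihydrofuran-2(3H)-one (both C4 epimers of the lactone ring) | O=C(C[C@@H](C)CC#C)C[C@@]1(C)OC(=O)CC1OO | intermediate
17 | (4aR)-3-hydroxy-4a-methyl-3-[(S)-2-methylpent-4-yn-1-yl]-3,4,4a,7a-tetrahydrofuro[3,2-c][1,2]dioxin-6(7H)-one (C7a epimers, C3 anomers) | OC1(C[C@@H](C)CC#C)C[C@@]2(C)OC(=O)CC2OO1 | intermediate
18 | (4aR)-3-methoxy-4a-methyl-3-[(S)-2-methylpent-4-yn-1-yl]-3,4,4a,7a-tetrahydrofuro[3,2-c][1,2]dioxin-6(7H)-one (C7a epimers, C3 anomers) | COC1(C[C@@H](C)CC#C)C[C@@]2(C)OC(=O)CC2OO1 | intermediate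
19 | (5R)-5-[(4S)-2-hydroperoxy-2-methoxy-4-methylhept-6-yn-1-yl]-5-methylfuran-2(5H)-one | COC(OO)(C[C@@H](C)CC#C)C[C@@]1(C)OC(=O)C=C1 | intermediate
20 | (4aR,7aR)-3-methoxy-4a-methyl-3-[(S)-2-methylpent-4-yn-1-yl]-3,4,4a,7a-tetrahydrofuro[3,2-c][1,2]dioxin-6(7H)-one (cis-fused, C3 anomers) | COC1(C[C@@H](C)CC#C)C[C@@]2(C)OC(=O)C[C@H]2OO1 | intermediate
21 | cis-fused peroxycarbenium triflate (C6=O+–O) derived from 20 | C#CC[C@H](C)CC1=[O+]O[C@@H]2CC(=O)O[C@]2(C)C1.[O-]S(=O)(=O)C(F)(F)F | intermediate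
22 | (3R,4aR,7aR)-3,4a-dimethyl-3-[(S)-2-methylpent-4-yn-1-yl]-3,4,4a,7a-tetrahydrofuro[3,2-c][1,2]dioxin-6(7H)-one | C#CC[C@H](C)C[C@]1(C)C[C@@]2(C)OC(=O)C[C@H]2OO1 | intermediate
23 | benzyl bromide | BrCc1ccccc1 | starting material
24 | prop-1-yn-1-ylmagnesium bromide | CC#C[Mg]Br | starting material
25 | but-2-yn-1-ylbenzene | CC#CCc1ccccc1 | intermediate
26 | chlorobis(cyclopentadienyl)[(E)-4-phenylbut-2-en-2-yl]zirconium | C/C(=C\Cc1ccccc1)[Zr](Cl)(C1C=CC=C1)C1C=CC=C1 | intermediate
27 | (E)-(3-iodobut-2-en-1-yl)benzene | C/C(I)=C\Cc1ccccc1 | intermediate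
28 | (E)-alkenyldimethylalane of 22 (AlMe2 on C11, cis to the new C10 methyl) | C[Al](C)/C=C(\C)C[C@H](C)C[C@]1(C)C[C@@]2(C)OC(=O)C[C@H]2OO1 | intermediate
29 | (3R,4aR,7aR)-3,4a-dimethyl-3-[(2S,4E,6E)-2,4,6-trimethyl-8-phenylocta-4,6-dien-1-yl]-3,4,4a,7a-tetrahydrofuro[3,2-c][1,2]dioxin-6(7H)-one | CC(=C\Cc1ccccc1)/C=C(\C)C[C@H](C)C[C@]1(C)C[C@@]2(C)OC(=O)C[C@H]2OO1 | target

**Step count and risk**
Total step count: 10. Longest linear sequence: 7 steps (1, 2, 4, 5, 6, 7, 10).

The three steps most likely to fail: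

Step 2 (auxiliary-controlled keteniminium [2+2]). An enol lactone has not been used as the alkene partner with this auxiliary, so both yield and facial selectivity are uncertain. The fallback sets out from 4 and returns at 15. Cycloaddition of 4 with dichloroketene (Cl3CCOCl, Zn–Cu, Et2O) gives racemic cis-fused 7,7-dichloro-1-methyl-2-oxabicyclo[3.2.0]heptane-3,6-dione F1. Dechlorination with Zn/AcOH gives 7 as the racemate, that is, together with its (1S,5S)-enantiomer F2. Step 4 with enantiopure 12 then gives 15 and the diastereomeric cyclobutanol with the enantiomeric core F3, which are separated by chromatography, and the route continues from 15 at the cost of half the material.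

Step 7 (the proposed peroxycarbenium C-methylation). Methyl transfer from AlMe3 to a peroxycarbenium ion has no precedent, and O–O cleavage or elimination could intervene. The fallback uses known chemistry, sets out from 17 and returns at 22. Et3N in CH2Cl2 expels hydrogen peroxide from the ring-opened form of 17 to give butenolide ketone F4. Lombardo methylenation (Zn, CH2Br2, TiCl4) gives the 1,1-disubstituted alkene F5. Mukaiyama–Isayama hydroperoxysilylation (Co(thd)2, O2, Et3SiH) gives the tertiary triethylsilyl peroxide F6 as a roughly 1:1 pair at C6. Desilylation (Bu4NF/AcOH) and Et2NH/CF3CH2OH peroxy-Michael cyclisation give 22 together with its C6 epimer F7, separated by chromatography.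

Step 10 (carboalumination and Negishi coupling on the peroxylactone). AlMe3/Cp2ZrCl2 may damage the O–O bond or the lactone. The fallback sets out from 15 and returns at 29, and moves the carboalumination ahead of the O2 insertion. Carboalumination of 15 (AlMe3, Cp2ZrCl2) and iodinolysis (I2) give the (E)-vinyl iodide cyclobutanol F8. The conditions of steps 5 to 7 then give the peroxyhemiketal F9, the cis-fused methyl peroxyketal F10 and the methylated vinyl iodide F11. Alkenylzirconocene 26 is transmetalated with ZnCl2 to the alkenylzinc chloride F12, and Pd(PPh3)4-catalysed Negishi coupling of F12 with F11 gives 29. The cost is that the vinyl iodide is present during the methylation, where it could act as a π-nucleophile.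

**Further compounds**
F1 | step 2 | racemic cis-fused 7,7-dichloro-1-methyl-2-oxabicyclo[3.2.0]heptane-3,6-dione (one enantiomer drawn) | O=C1C(Cl)(Cl)[C@@]2(C)OC(=O)C[C@@H]12
F2 | step 2 | (1S,5S)-1-methyl-2-oxabicyclo[3.2.0]heptane-3,6-dione (enantiomer of 7 in the racemate) | O=C1C[C@]2(C)OC(=O)C[C@H]12
F3 | step 2 | (1S,5R,6R)-6-hydroxy-1-methyl-6-[(S)-2-methylpent-4-yn-1-yl]-2-oxabicyclo[3.2.0]heptan-3-one (diastereomer of 15) | O[C@]1(C[C@@H](C)CC#C)C[C@]2(C)OC(=O)C[C@H]12
F4 | step 7 | (5R)-5-methyl-5-[(4S)-4-methyl-2-oxohept-6-yn-1-yl]furan-2(5H)-one | O=C(C[C@@H](C)CC#C)C[C@@]1(C)OC(=O)C=C1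
F5 | step 7 | (5R)-5-methyl-5-[(4R)-4-methyl-2-methylidenehept-6-yn-1-yl]furan-2(5H)-one | C=C(C[C@@H](C)CC#C)C[C@@]1(C)OC(=O)C=C1
F6 | step 7 | (5R)-5-[(4S)-2,4-dimethyl-2-(triethylsilylperoxy)hept-6-yn-1-yl]-5-methylfuran-2(5H)-one (both C2 epimers of the chain) | CC[Si](CC)(CC)OOC(C)(C[C@@H](C)CC#C)C[C@@]1(C)OC(=O)C=C1
F7 | step 7 | (3S,4aR,7aR)-3,4a-dimethyl-3-[(S)-2-methylpent-4-yn-1-yl]-3,4,4a,7a-tetrahydrofuro[3,2-c][1,2]dioxin-6(7H)-one (C6 epimer of 22) | C#CC[C@H](C)C[C@@]1(C)C[C@@]2(C)OC(=O)C[C@H]2OO1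
F8 | step 10 | (1R,5S,6S)-6-hydroxy-6-[(2S,4E)-5-iodo-2,4-dimethylpent-4-en-1-yl]-1-methyl-2-oxabicyclo[3.2.0]heptan-3-one | O[C@@]1(C[C@@H](C)C/C(C)=C/I)C[C@@]2(C)OC(=O)C[C@@H]12
F9 | step 10 | (4aR)-3-hydroxy-3-[(2S,4E)-5-iodo-2,4-dimethylpent-4-en-1-yl]-4a-methyl-3,4,4a,7a-tetrahydrofuro[3,2-c][1,2]dioxin-6(7H)-one (C7a epimers, C3 anomers) | OC1(C[C@@H](C)C/C(C)=C/I)C[C@@]2(C)OC(=O)CC2OO1
F10 | step 10 | (4aR,7aR)-3-[(2S,4E)-5-iodo-2,4-dimethylpent-4-en-1-yl]-3-methoxy-4a-methyl-3,4,4a,7a-tetrahydrofuro[3,2-c][1,2]dioxin-6(7H)-one (C3 anomers) | COC1(C[C@@H](C)C/C(C)=C/I)C[C@@]2(C)OC(=O)C[C@H]2OO1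
F11 | step 10 | (3R,4aR,7aR)-3-[(2S,4E)-5-iodo-2,4-dimethylpent-4-en-1-yl]-3,4a-dimethyl-3,4,4a,7a-tetrahydrofuro[3,2-c][1,2]dioxin-6(7H)-one | I/C=C(\C)C[C@H](C)C[C@]1(C)C[C@@]2(C)OC(=O)C[C@H]2OO1
F12 | step 10 | chloro[(E)-4-phenylbut-2-en-2-yl]zinc | C/C(=C\Cc1ccccc1)[Zn]Cl
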